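## Structural features

The target is a 2,3-dihydro-1,4-benzodioxine (ring C) fused to benzene ring B. C7 of ring C carries the 4-hydroxy-3,5-dimethoxyphenyl ring A and is bound to ring oxygen Oa; C8 carries the hydroxymethyl carbon C9 and is bound to ring oxygen Ob (C8 and C7 are C2 and C3 in benzodioxine numbering). Ring B bears an (E)-propenal chain para to the carbon holding Ob and meta to the carbon holding Oa, so the two ring oxygens are not interchangeable and any plan must tell them apart. C7 and C8 are adjacent stereocentres, both S, with the aryl and hydroxymethyl groups trans. The trans arrangement is the thermodynamic one and can be reached by equilibration through the ring A quinone methide, because C7 is a benzylic aryl ether para to a free phenol; the same feature makes the C7–Oa bond sensitive to base and acid. The other fragile groups are the enal (conjugate addition, light, a second olefination), the oxidisable syringyl phenol and the primary alcohol. The real difficulties are therefore the placement of Oa and Ob relative to the side chain and the absolute configuration at C8, not the relative configuration. The key step exploits the fact that C7, C8, C9 and the C9 oxygen are the four ring atoms of an oxetane: O–C7 is the carbonyl group of syringaldehyde, C9=C8–Ob is an aryl vinyl ether of ring B, and the strain of that ring later pays for moving C7 from the oxetane oxygen to Oa.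

## Logic of the disconnections

**20 ⇒ 18 + 19.** The C=C bond of the propenal chain is cut. The enal is the most fragile group and is best made last; without it the molecule is an aromatic aldehyde that tolerates base, mild acid and enzymes. The forward step must give the E olefin and stop after one two-carbon extension.

**18 ⇒ 17 ⇒ 16.** No skeletal bond is cut; the single enantiomer is traced back to the racemate through the C9 acetate. The step that creates C8 joins two flat, achiral partners and cannot be made enantioselective with known chemistry, so the absolute configuration is deferred to a resolution at the primary hydroxyl next to C8. The forward steps need a hydrolase that tells the antipodes apart; using it once for acylation and once for deacylation multiplies its selectivity.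

**16 ⇒ 12.** The Oa–C7 bond is cut and C7 is reconnected to the C9 oxygen, which contracts the dioxane to an oxetane; the formyl group returns to a dioxolane and both phenols to acetates. This turns a six-membered ring with two different aryl ether bonds and two stereocentres into a four-membered ring that one cycloaddition can build. The configuration at C7 in 12 is irrelevant because C7 is formed again. The forward step must break C7–O and not C9–O, deliver Oa to C7 and not to C9, and end trans.

**12 ⇒ 2 + 11.** The C7–C8 and O–C9 bonds are cut. This is the largest simplification: two achiral benzene derivatives, each from a commercial aldehyde. The forward step must join the carbonyl oxygen to the CH2 terminus of the enol ether, and the partners must carry no free O–H and no second carbonyl group.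

**2 ⇒ 1.** The acetyl C–O bond is cut; the forward step is a plain acylation of a hindered phenol.

**11 ⇒ 8 (through 9 and 10).** The C8=C9 double bond is traced back to a 2-chloroethyl ether and the acetate to a silyl ether. The vinyl ether is too acid-labile to be carried through acetal formation, and an acetate would not survive the base needed for the elimination. A free ortho phenoxide would displace the halide and close a benzodioxane, so that oxygen must be capped by a base-stable group during the elimination. The forward step therefore must eliminate before it desilylates.

**8 ⇒ 7 ⇒ 5 ⇒ 3 + 4 (with 6).** The Si–O bond, the two acetal C–O bonds and the Ob–CH2 ether bond are cut. The regiochemistry of the whole synthesis (Ob para to the side chain) is fixed here by the different acidity of the two phenols of 3. The forward alkylation must stop at the monoether, without ring closure by the second hydroxyl; for that reason the two-carbon unit carries one good and one poor leaving group rather than two equal ones.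

## Other disconnections considered

**Alternative 1:** Ring B itself is taken apart: the three C–C bonds of a [2+2+2] cyclotrimerisation are cut, and the bond between the carbons that carry Oa and Ob is at the same time the bond that closes the dioxane.
- Forward step: the bis-ynol ether A1, with an ethynyl group on Oa and a (trimethylsilyl)ethynyl group on Ob, would be co-trimerised with 3,3-diethoxyprop-1-yne A2 under Cp*RuCl(cod) to give the benzodioxane A3.
- In its favour: both stereocentres would be in place before the key step and could come from an asymmetric dihydroxylation. No resolution and no loss of half the material would be needed; on this point the alternative is better than the chosen plan.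
- The Oa/Ob regiochemistry is encoded by the silyl group. If the alkyne inserts in the expected orientation, this is equal in certainty to the acidity-controlled alkylation of step 2.
- Against it: ynol ethers of secondary alcohols are laborious to make and fragile. One with a β-hydrogen can lose a ketene by a retro-ene path, and the benzylic ether at C7 is the worst case. Two different ynol ethers must be installed on neighbouring oxygens one after the other, and ruthenacycle formation from two oxygen-substituted alkynes is not routine.
- After the key step the aryl–silicon bond, the benzyl ether, the silyl ether and the acetal must all be removed before the same Wittig step, and the benzyl ether must go before the enal exists.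
- Comparison: the alternative builds the arene last on a metal template; the chosen plan takes both arenes from commercial aldehydes and spends its key step on the heterocycle. In step count the alternative would be clearly longer.

**Alternative 2:** Only the Oa–C7 bond is cut. This leaves the open aryl ether A4, with the C8–Ob bond and the C8 configuration in place and C7 as a methylene group.
- Forward step: a 4-alkylphenol oxidase of the vanillyl alcohol oxidase family, or Ag2O as a chemical substitute, would dehydrogenate C7 to the ring A quinone methide, and Oa would add to C7 to give A5.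
- In its favour: the ring closure is the same quinone methide addition as in step 7 of the chosen plan, so the trans outcome is equally well founded. A5 is the same substance as 18, so the endgame is identical.
- The stereocentre would come from the chiral pool or from asymmetric synthesis instead of a resolution, and the sequence would probably be several steps shorter. On stereochemical economy and on step count this alternative is the better one.
- Against it: oxidases of this class normally hand the quinone methide to water in the active site, and it is open whether they accept a substrate with a bulky aryloxy group next to the reacting carbon. With Ag2O, an oxidant meets two free phenols and an aldehyde.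
- The quinone methide has a hydrogen on C8 and can tautomerise to a 4-hydroxystyrene, which would erase the stereocentre the alternative relies on. In the chosen plan the corresponding intermediate 14 is racemic at that stage and has nothing to lose.
- Comparison: the chosen plan reaches the quinone methide without an oxidant, by strain release, and pays for that with the resolution.

**Alternative 3:** The Ob–C8 and C7–C8 bonds are cut, so that C8 with a carboxyl substituent is inserted as a carbene carbon into the five-membered acetal A6, a 2-aryl-1,3-benzodioxole.
- Forward step: the copper carbene from tert-butyl diazoacetate A7 (CuOTf, chiral bisoxazoline) would add to Ob, and the oxonium ylide would shift C7 from oxygen to carbon ([1,2]-shift of the Stevens type) to give the ester A8.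
- In its favour: A6 is one acetalisation away from a catechol and an aldehyde, so the way to the key step is shorter than in the chosen plan. A catalytic asymmetric insertion would in principle set both centres at once without a resolution. On both counts the alternative is better on paper.
- Against it: aryl ether oxygens are weak donors towards copper carbenes, and cyclopropanation of the electron-rich arenes or insertion into the acetal C–H bond are likely to compete. Oa and Ob differ only by a distant silyloxy group, so the choice of oxygen is not secured. The [1,2]-shift passes through a radical or ion pair at C7, so neither the trans relationship nor transfer of chirality from the catalyst is assured.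
- Ring expansions of this kind are established for oxetanes and aliphatic acetals but not for benzodioxoles, so the key step would be new chemistry, whereas the chosen key step belongs to a known reaction class.
- After the key step the ester must be reduced, the silyl ether turned into a leaving group and cross-coupled to bring in the three-carbon chain, and the benzyl ether removed without hydrogenating the enal. The total would be longer than the chosen plan.

Key step: step 6

Remark on the chemistry: Candida antarctica lipase B is assumed to acylate the (2S,3S) antipode of 16 faster, by analogy with its preference among related trans-3-aryl-2-(hydroxymethyl)-1,4-benzodioxanes. If the preference is the reverse, the unreacted alcohol of step 8 is 18 and step 9 falls away. Compounds 12 to 16 are racemic; their SMILES show the antipode that leads to 20.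

## Route

Step 1
Reactants: 1 syringaldehyde (4-hydroxy-3,5-dimethoxybenzaldehyde)
Product: 2 4-formyl-2,6-dimethoxyphenyl acetate
Conditions: Ac2O, pyridine, DMAP (cat.), CH2Cl2, rt
Reagents that add atoms: acetic anhydride CC(=O)OC(C)=O
Why: O-Acylation of the hindered phenol under nucleophilic catalysis; the acetate removes the phenolic hydrogen that would quench an excited carbonyl group and weakens the donor character of the 4-oxygen, which helps the aldehyde keep a reactive n,π* triplet.

Step 2
Reactants: 3 3,4-dihydroxybenzaldehyde; 4 1-bromo-2-chloroethane
Product: 5 4-(2-chloroethoxy)-3-hydroxybenzaldehyde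
Conditions: NaHCO3 (1.0 equiv), DMF, 45 °C; 4 in tenfold excess
Reagents that add atoms: none
Why: Williamson ether synthesis under acidity control: the 4-hydroxyl, conjugated with the formyl group, is the only phenol that hydrogencarbonate ionises, and its phenoxide displaces bromide far faster than chloride. With no base left over and chloride as the remaining leaving group, the 3-hydroxyl should not close a benzodioxane; a dihalide with two equal leaving groups or an excess of base would invite that ring closure.

Step 3
Reactants: 5 4-(2-chloroethoxy)-3-hydroxybenzaldehyde; 6 ethane-1,2-diol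
Product: 7 2-(2-chloroethoxy)-5-(1,3-dioxolan-2-yl)phenol
Conditions: PPTS (cat.), toluene, reflux, Dean–Stark trap; Et3N before work-up
Reagents that add atoms: none
Why: Acid-catalysed acetalisation with azeotropic removal of water; it must come before the vinyl ether exists, because an aryl vinyl ether would add the diol under the same acid.

Step 4
Reactants: 7 2-(2-chloroethoxy)-5-(1,3-dioxolan-2-yl)phenol
Product: 8 [2-(2-chloroethoxy)-5-(1,3-dioxolan-2-yl)phenoxy]tri(propan-2-yl)silane
Conditions: chlorotri(propan-2-yl)silane, imidazole, DMF, rt
Reagents that add atoms: chlorotri(propan-2-yl)silane CC(C)[Si](Cl)(C(C)C)C(C)C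
Why: Imidazole-assisted silylation of the phenol; the bulky silyl ether survives tert-butoxide and keeps the ortho oxygen from displacing chloride in the next step, which an acetate or a free phenol could not do.

Step 5
Reactants: 8 [2-(2-chloroethoxy)-5-(1,3-dioxolan-2-yl)phenoxy]tri(propan-2-yl)silane
Product: 11 5-(1,3-dioxolan-2-yl)-2-(ethenyloxy)phenyl acetate, via silyl vinyl ether 9 (not isolated), via vinyloxyphenoxide 10 (not isolated)
Conditions: t-BuOK, THF–DMSO (4:1), 0 °C → rt; then Bu4NF, 0 °C; then Ac2O, 0 °C → rt; NaHCO3 work-up
Reagents that add atoms: acetic anhydride CC(=O)OC(C)=O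
Why: E2 dehydrochlorination of the 2-aryloxyethyl chloride by the hindered base gives the aryl vinyl ether; only then does fluoride cleave the silyl ether, when the phenoxide has nothing left to alkylate, and the phenoxide is trapped as the acetate in the same flask. The acetate is wanted on Oa because it makes ring B a poorer electron donor towards the excited aldehyde and can later be removed together with the ring A acetate.

Step 6
Reactants: 2 4-formyl-2,6-dimethoxyphenyl acetate; 11 5-(1,3-dioxolan-2-yl)-2-(ethenyloxy)phenyl acetate
Product: 12 4-{3-[2-(acetyloxy)-4-(1,3-dioxolan-2-yl)phenoxy]oxetan-2-yl}-2,6-dimethoxyphenyl acetate (racemic at C3 of the oxetane; both C2 epimers)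
Conditions: hν (350 nm, Pyrex), degassed benzene, 15 °C; 11 in threefold excess, recovered
Reagents that add atoms: none
Why: Light of 350 nm is absorbed only by the n,π* band of 2; after intersystem crossing, the electrophilic oxygen of the triplet attacks the terminal CH2 of enol ether 11 and forms the O–C9 bond, leaving a triplet 1,4-biradical with one centre on benzylic C7 and the other on C8 next to the aryloxy oxygen. Spin inversion and radical combination then form the C7–C8 bond and close the four-membered ring, so the ring closure is the collapse of a 1,4-biradical in a stepwise [2+2] cycloaddition. The closest known reaction type is the Paternò–Büchi addition of aromatic aldehydes to alkyl and silyl enol ethers, which gives 2-aryloxetanes with the oxygen substituent on C3. Regioselectivity is the one selectivity the route cannot do without; it rests on the preference for the oxygen-stabilised secondary radical at C8 over a primary radical at C9, and the minor 2-aryloxy isomer is an acetal that should be lost or separated on silica. C8 is created without control because both partners are achiral and flat, so 12 is racemic; C7 is set relative to C8 by the geometry in which the biradical crosses to the singlet, and its outcome does not matter because C7 is formed again in step 7. Chemoselectivity is secured by the substrates: both phenols are acetylated so that no O–H can quench the triplet, the ring B formyl group is masked so that only one carbonyl is excited, the Pyrex filter keeps light away from the arenes and the product, and the excess of 11 lets addition to the alkene outrun hydrogen abstraction from the acetal C–H.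

Step 7
Reactants: 12 4-{3-[2-(acetyloxy)-4-(1,3-dioxolan-2-yl)phenoxy]oxetan-2-yl}-2,6-dimethoxyphenyl acetate
Product: 16 racemic (2RS,3RS)-3-(4-hydroxy-3,5-dimethoxyphenyl)-2-(hydroxymethyl)-2,3-dihydro-1,4-benzodioxine-6-carbaldehyde, via diphenol oxetane 13 (not isolated), via quinone methide 14 (not isolated), via benzodioxane acetal 15 (not isolated)
Conditions: K2CO3, MeOH–THF (1:1), rt → 50 °C; AcOH to pH 6, evaporate; then PPTS, acetone–H2O (9:1), 40 °C
Reagents that add atoms: water O
Why: Methanolysis removes both aryl acetates, the unhindered one on ring B first; the ring A phenoxide then expels the strained oxetane oxygen from benzylic C7 (the alkaline quinone methide route of 4-hydroxybenzyl ethers), and the ring B phenoxide Oa adds to C7 in a 6-exo-trig conjugate addition, while C9 keeps the former carbonyl oxygen as its hydroxyl. This addition is reversible under the conditions, so C7 should settle trans to the untouched C8 from either epimer of 12; mild acid then hydrolyses the dioxolane, which is far more labile than the benzylic aryl ether.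

Step 8
Reactants: 16 racemic (2RS,3RS)-3-(4-hydroxy-3,5-dimethoxyphenyl)-2-(hydroxymethyl)-2,3-dihydro-1,4-benzodioxine-6-carbaldehyde
Product: 17 [(2S,3S)-6-formyl-3-(4-hydroxy-3,5-dimethoxyphenyl)-2,3-dihydro-1,4-benzodioxin-2-yl]methyl acetate
Conditions: Candida antarctica lipase B (immobilised), vinyl acetate, MTBE–THF (4:1), 35 °C, stopped near 40% conversion; chromatography
Reagents that add atoms: vinyl acetate CC(=O)OC=C
Why: Kinetic resolution by lipase-catalysed transesterification of the primary alcohol next to C8; the enol ester makes the acyl transfer irreversible and the hindered phenol stays free. No stereocentre is formed: the enzyme is expected to acylate the (2S,3S) antipode faster, and the slower (2R,3R) alcohol is removed by chromatography.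

Step 9
Reactants: 17 [(2S,3S)-6-formyl-3-(4-hydroxy-3,5-dimethoxyphenyl)-2,3-dihydro-1,4-benzodioxin-2-yl]methyl acetate
Product: 18 (2S,3S)-3-(4-hydroxy-3,5-dimethoxyphenyl)-2-(hydroxymethyl)-2,3-dihydro-1,4-benzodioxine-6-carbaldehyde
Conditions: Candida antarctica lipase B (immobilised), n-BuOH, MTBE, 40 °C, stopped short of full conversion; chromatography
Reagents that add atoms: none
Why: Lipase-catalysed alcoholysis under neutral conditions; the enzyme keeps the enantiopreference of step 8, so the deacylation acts as a second resolution pass and should raise the enantiomeric purity while leaving the base- and acid-sensitive C7–Oa bond alone.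

Step 10
Reactants: 18 (2S,3S)-3-(4-hydroxy-3,5-dimethoxyphenyl)-2-(hydroxymethyl)-2,3-dihydro-1,4-benzodioxine-6-carbaldehyde; 19 (triphenylphosphoranylidene)acetaldehyde
Product: 20 (2E)-3-[(2S,3S)-3-(4-hydroxy-3,5-dimethoxyphenyl)-2-(hydroxymethyl)-2,3-dihydro-1,4-benzodioxin-6-yl]prop-2-enal
Conditions: THF, 65 °C; 19 (1.2 equiv)
Reagents that add atoms: none
Why: Wittig olefination with a formyl-stabilised ylide, which gives the E-enal and needs no base, so the free phenol and alcohol do not interfere and neither stereocentre is touched; a small excess of ylide limits a second homologation.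

## Compound list

1 | syringaldehyde (4-hydroxy-3,5-dimethoxybenzaldehyde) | COc1cc(C=O)cc(OC)c1O | starting material
2 | 4-formyl-2,6-dimethoxyphenyl acetate | COc1cc(C=O)cc(OC)c1OC(C)=O | intermediate
3 | 3,4-dihydroxybenzaldehyde | O=Cc1ccc(O)c(O)c1 | starting material
4 | 1-bromo-2-chloroethane | ClCCBr | starting material
5 | 4-(2-chloroethoxy)-3-hydroxybenzaldehyde | O=Cc1ccc(OCCCl)c(O)c1 | intermediate
6 | ethane-1,2-diol | OCCO | starting material
7 | 2-(2-chloroethoxy)-5-(1,3-dioxolan-2-yl)phenol | Oc1cc(C2OCCO2)ccc1OCCCl | intermediate
8 | [2-(2-chloroethoxy)-5-(1,3-dioxolan-2-yl)phenoxy]tri(propan-2-yl)silane | CC(C)[Si](Oc1cc(C2OCCO2)ccc1OCCCl)(C(C)C)C(C)C | intermediate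
9 | [5-(1,3-dioxolan-2-yl)-2-(ethenyloxy)phenoxy]tri(propan-2-yl)silane (formed in the flask) | C=COc1ccc(C2OCCO2)cc1O[Si](C(C)C)(C(C)C)C(C)C | intermediate
10 | 5-(1,3-dioxolan-2-yl)-2-(ethenyloxy)phenol, present as its phenoxide (formed in the flask) | C=COc1ccc(C2OCCO2)cc1O | intermediate
11 | 5-(1,3-dioxolan-2-yl)-2-(ethenyloxy)phenyl acetate | C=COc1ccc(C2OCCO2)cc1OC(C)=O | intermediate
12 | 4-{3-[2-(acetyloxy)-4-(1,3-dioxolan-2-yl)phenoxy]oxetan-2-yl}-2,6-dimethoxyphenyl acetate (racemic, 3S antipode drawn; both C2 epimers) | COc1cc(C2OC[C@@H]2Oc3ccc(C4OCCO4)cc3OC(C)=O)cc(OC)c1OC(C)=O | intermediate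
13 | 4-{3-[4-(1,3-dioxolan-2-yl)-2-hydroxyphenoxy]oxetan-2-yl}-2,6-dimethoxyphenol (racemic, 3S antipode drawn; both C2 epimers; formed in the flask) | COc1cc(C2OC[C@@H]2Oc3ccc(C4OCCO4)cc3O)cc(OC)c1O | intermediate
14 | 4-{2-[4-(1,3-dioxolan-2-yl)-2-hydroxyphenoxy]-3-hydroxypropylidene}-2,6-dimethoxycyclohexa-2,5-dien-1-one (racemic, antipode leading to 20 drawn; formed in the flask) | COC1=CC(=C[C@H](CO)Oc2ccc(C3OCCO3)cc2O)C=C(OC)C1=O | intermediate
15 | 4-[(2RS,3RS)-7-(1,3-dioxolan-2-yl)-3-(hydroxymethyl)-2,3-dihydro-1,4-benzodioxin-2-yl]-2,6-dimethoxyphenol (racemic trans, 2S,3S antipode drawn; formed in the flask) | COc1cc([C@@H]2Oc3cc(C4OCCO4)ccc3O[C@H]2CO)cc(OC)c1O | intermediate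
16 | (2RS,3RS)-3-(4-hydroxy-3,5-dimethoxyphenyl)-2-(hydroxymethyl)-2,3-dihydro-1,4-benzodioxine-6-carbaldehyde (racemic trans, 2S,3S antipode drawn) | COc1cc([C@@H]2Oc3cc(C=O)ccc3O[C@H]2CO)cc(OC)c1O | intermediate
17 | [(2S,3S)-6-formyl-3-(4-hydroxy-3,5-dimethoxyphenyl)-2,3-dihydro-1,4-benzodioxin-2-yl]methyl acetate | COc1cc([C@@H]2Oc3cc(C=O)ccc3O[C@H]2COC(C)=O)cc(OC)c1O | intermediate
18 | (2S,3S)-3-(4-hydroxy-3,5-dimethoxyphenyl)-2-(hydroxymethyl)-2,3-dihydro-1,4-benzodioxine-6-carbaldehyde | COc1cc([C@@H]2Oc3cc(C=O)ccc3O[C@H]2CO)cc(OC)c1O | intermediate
19 | (triphenylphosphoranylidene)acetaldehyde | O=CC=P(c1ccccc1)(c1ccccc1)c1ccccc1 | starting material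
20 | (2E)-3-[(2S,3S)-3-(4-hydroxy-3,5-dimethoxyphenyl)-2-(hydroxymethyl)-2,3-dihydro-1,4-benzodioxin-6-yl]prop-2-enal | COc1cc([C@@H]2Oc3cc(/C=C/C=O)ccc3O[C@H]2CO)cc(OC)c1O | target

## Step count and least certain steps

Total step count: 10. Longest linear sequence: 9 steps (steps 2 to 10, from 3 to 20); step 1 is a one-step branch.

**Step 6 (key step).** The most likely failure is unproductive decay of the excited aldehyde, so that conversion stalls. Both arenes can quench the triplet by charge transfer, the acetal C–H of 11 and of 12 can donate a hydrogen atom, and the three oxygen substituents of 2 may bring a π,π* triplet close to the reactive n,π* state. A second concern is incomplete regiocontrol in the first bond formation. The fallback sets out from 3 and 2 and returns at 16; it makes the C7–C8 bond thermally by an aldol addition and closes the dioxane from the open 1,3-diol. Alkylation of 3 with ethyl bromoacetate under the conditions of step 2 gives ethyl (4-formyl-2-hydroxyphenoxy)acetate F1. Acetalisation with 6 as in step 3 gives ethyl [4-(1,3-dioxolan-2-yl)-2-hydroxyphenoxy]acetate F2, and silylation as in step 4 gives ethyl (4-(1,3-dioxolan-2-yl)-2-{[tri(propan-2-yl)silyl]oxy}phenoxy)acetate F3. Its lithium enolate (LiN(CHMe2)2, THF, −78 °C) adds to 2 to give ethyl 3-[4-(acetyloxy)-3,5-dimethoxyphenyl]-2-(4-(1,3-dioxolan-2-yl)-2-{[tri(propan-2-yl)silyl]oxy}phenoxy)-3-hydroxypropanoate F4. LiBH4 in THF reduces the ester and removes the aryl acetate to give 2-(4-(1,3-dioxolan-2-yl)-2-{[tri(propan-2-yl)silyl]oxy}phenoxy)-1-(4-hydroxy-3,5-dimethoxyphenyl)propane-1,3-diol F5. Bu4NF frees the ring B phenol to give 2-[4-(1,3-dioxolan-2-yl)-2-hydroxyphenoxy]-1-(4-hydroxy-3,5-dimethoxyphenyl)propane-1,3-diol F6. Dilute aqueous HCl in THF then ionises the 4-hydroxybenzylic alcohol, lets Oa close the ring trans and hydrolyses the acetal, which gives 16.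

**Step 7.** The most likely failure is interception of the quinone methide by methanol before Oa can add, or an oxetane that does not open at 50 °C because an alkoxide is a poor leaving group even with ring strain. Ring closure at C9 instead of C7 is a lesser concern. The fallback sets out from 12 and returns at 15; it expands the ring under acid, without a free quinone methide. Hydrazine acetate in DMF at 0 °C should remove only the unhindered ring B acetate and give 4-{3-[4-(1,3-dioxolan-2-yl)-2-hydroxyphenoxy]oxetan-2-yl}-2,6-dimethoxyphenyl acetate F7. A catalytic amount of Sc(OTf)3 or diphenyl phosphate in dry CH2Cl2 then opens the oxetane at the benzylic carbon with Oa as the nucleophile, an acid-promoted intramolecular opening of an oxetane by a phenol. This gives 4-[7-(1,3-dioxolan-2-yl)-3-(hydroxymethyl)-2,3-dihydro-1,4-benzodioxin-2-yl]-2,6-dimethoxyphenyl acetate F8 as a cis/trans mixture. K2CO3 in MeOH removes the remaining acetate and equilibrates C7 to trans, now from the benzodioxane side, to give 15, which is hydrolysed as in the second half of step 7.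

**Step 8.** The most likely failure is insufficient discrimination between the antipodes, because the stereocentre carries an oxygen atom and lies one carbon away from the reacting hydroxyl; a preference opposite to the assumed one is also possible. The fallback sets out from 16 and returns at 18. It is a physical resolution by preparative chromatography on a cellulose tris(3,5-dimethylphenylcarbamate) stationary phase with supercritical CO2–MeOH, with the antipodes assigned by comparing their circular dichroism with that of related (S,S)-benzodioxanes. No new compound is made on this path (entry F0), and step 9 is not needed.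

**Step 2.** The most likely failure is ring closure of 5 by its own 3-hydroxyl with loss of chloride, or dialkylation; both grow when base is present in excess. The fallback sets out from 3 and returns at 9; it reverses the order of events and transfers the vinyl group with copper. Double deprotonation of 3 (NaH, 2.1 equiv, DMF, 0 °C) and one equivalent of chlorotri(propan-2-yl)silane should silylate the more basic 3-oxide and give 4-hydroxy-3-{[tri(propan-2-yl)silyl]oxy}benzaldehyde F9. Acetalisation with 6 as in step 3 gives 4-(1,3-dioxolan-2-yl)-2-{[tri(propan-2-yl)silyl]oxy}phenol F10. Chan–Lam vinylation (2,4,6-trivinylcyclotriboroxane–pyridine complex, Cu(OAc)2, pyridine, CH2Cl2, air, rt) gives 9, which is desilylated and acetylated as in the second half of step 5.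

**Step 10.** The most likely failure is a second olefination, because the enal formed is itself an aldehyde and competes with the electron-rich aromatic aldehyde for the ylide. The fallback sets out from 18 and returns at 20; it brings in the two carbons with the aldehyde masked. Wittig reaction with the ylide from (1,3-dioxolan-2-ylmethyl)triphenylphosphonium bromide (t-BuOK, 3 equiv to cover phenol and alcohol, THF, 0 °C → rt) gives 4-[(2S,3S)-7-[2-(1,3-dioxolan-2-yl)ethenyl]-3-(hydroxymethyl)-2,3-dihydro-1,4-benzodioxin-2-yl]-2,6-dimethoxyphenol F11 as an E/Z mixture that cannot react further with the ylide. PPTS in acetone–water, followed by a short treatment with dilute acid if needed, then hydrolyses the acetal and isomerises the olefin to the E-enal 20.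

## Further compounds

F1 | step 6 | ethyl (4-formyl-2-hydroxyphenoxy)acetate | CCOC(=O)COc1ccc(C=O)cc1O
F2 | step 6 | ethyl [4-(1,3-dioxolan-2-yl)-2-hydroxyphenoxy]acetate | CCOC(=O)COc1ccc(C2OCCO2)cc1O
F3 | step 6 | ethyl (4-(1,3-dioxolan-2-yl)-2-{[tri(propan-2-yl)silyl]oxy}phenoxy)acetate | CCOC(=O)COc1ccc(C2OCCO2)cc1O[Si](C(C)C)(C(C)C)C(C)C
F4 | step 6 | ethyl 3-[4-(acetyloxy)-3,5-dimethoxyphenyl]-2-(4-(1,3-dioxolan-2-yl)-2-{[tri(propan-2-yl)silyl]oxy}phenoxy)-3-hydroxypropanoate (racemic, both diastereomers) | CCOC(=O)C(Oc1ccc(C2OCCO2)cc1O[Si](C(C)C)(C(C)C)C(C)C)C(O)c1cc(OC)c(OC(C)=O)c(OC)c1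
F5 | step 6 | 2-(4-(1,3-dioxolan-2-yl)-2-{[tri(propan-2-yl)silyl]oxy}phenoxy)-1-(4-hydroxy-3,5-dimethoxyphenyl)propane-1,3-diol (racemic, both diastereomers) | COc1cc(C(O)C(CO)Oc2ccc(C3OCCO3)cc2O[Si](C(C)C)(C(C)C)C(C)C)cc(OC)c1O
F6 | step 6 | 2-[4-(1,3-dioxolan-2-yl)-2-hydroxyphenoxy]-1-(4-hydroxy-3,5-dimethoxyphenyl)propane-1,3-diol (racemic, both diastereomers) | COc1cc(C(O)C(CO)Oc2ccc(C3OCCO3)cc2O)cc(OC)c1O
F7 | step 7 | 4-{3-[4-(1,3-dioxolan-2-yl)-2-hydroxyphenoxy]oxetan-2-yl}-2,6-dimethoxyphenyl acetate (racemic, 3S antipode drawn; both C2 epimers) | COc1cc(C2OC[C@@H]2Oc3ccc(C4OCCO4)cc3O)cc(OC)c1OC(C)=O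
F8 | step 7 | 4-[7-(1,3-dioxolan-2-yl)-3-(hydroxymethyl)-2,3-dihydro-1,4-benzodioxin-2-yl]-2,6-dimethoxyphenyl acetate (racemic, 3S antipode drawn; cis/trans mixture) | COc1cc(C2Oc3cc(C4OCCO4)ccc3O[C@H]2CO)cc(OC)c1OC(C)=O
F0 | step 8 | none | none
F9 | step 2 | 4-hydroxy-3-{[tri(propan-2-yl)silyl]oxy}benzaldehyde | O=Cc1ccc(O)c(O[Si](C(C)C)(C(C)C)C(C)C)c1
F10 | step 2 | 4-(1,3-dioxolan-2-yl)-2-{[tri(propan-2-yl)silyl]oxy}phenol | Oc1ccc(C2OCCO2)cc1O[Si](C(C)C)(C(C)C)C(C)C
F11 | step 10 | 4-[(2S,3S)-7-[2-(1,3-dioxolan-2-yl)ethenyl]-3-(hydroxymethyl)-2,3-dihydro-1,4-benzodioxin-2-yl]-2,6-dimethoxyphenol (E/Z mixture) | COc1cc([C@@H]2Oc3cc(C=CC4OCCO4)ccc3O[C@H]2CO)cc(OC)c1O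
A1 | alternative 1 | tert-butyl{[(2S,3S)-3-[4-(benzyloxy)-3,5-dimethoxyphenyl]-3-(ethynyloxy)-2-{[(trimethylsilyl)ethynyl]oxy}propyl]oxy}dimethylsilane | COc1cc([C@H](OC#C)[C@@H](OC#C[Si](C)(C)C)CO[Si](C)(C)C(C)(C)C)cc(OC)c1OCc1ccccc1
A2 | alternative 1 | 3,3-diethoxyprop-1-yne | C#CC(OCC)OCC
A3 | alternative 1 | tert-butyl{[(2S,3S)-3-[4-(benzyloxy)-3,5-dimethoxyphenyl]-6-(diethoxymethyl)-8-(trimethylsilyl)-2,3-dihydro-1,4-benzodioxin-2-yl]methoxy}dimethylsilane | COc1cc([C@@H]2Oc3cc(C(OCC)OCC)cc([Si](C)(C)C)c3O[C@H]2CO[Si](C)(C)C(C)(C)C)cc(OC)c1OCc1ccccc1
A4 | alternative 2 | 3-hydroxy-4-{[(2R)-1-hydroxy-3-(4-hydroxy-3,5-dimethoxyphenyl)propan-2-yl]oxy}benzaldehyde | COc1cc(C[C@H](CO)Oc2ccc(C=O)cc2O)cc(OC)c1O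
A5 | alternative 2 | (2S,3S)-3-(4-hydroxy-3,5-dimethoxyphenyl)-2-(hydroxymethyl)-2,3-dihydro-1,4-benzodioxine-6-carbaldehyde (identical with 18) | COc1cc([C@@H]2Oc3cc(C=O)ccc3O[C@H]2CO)cc(OC)c1O
A6 | alternative 3 | ({2-[4-(benzyloxy)-3,5-dimethoxyphenyl]-1,3-benzodioxol-5-yl}oxy)tri(propan-2-yl)silane (racemic at C2) | COc1cc(C2Oc3ccc(O[Si](C(C)C)(C(C)C)C(C)C)cc3O2)cc(OC)c1OCc1ccccc1
A7 | alternative 3 | tert-butyl diazoacetate | [N-]=[N+]=CC(=O)OC(C)(C)C
A8 | alternative 3 | tert-butyl (2R,3S)-3-[4-(benzyloxy)-3,5-dimethoxyphenyl]-6-{[tri(propan-2-yl)silyl]oxy}-2,3-dihydro-1,4-benzodioxine-2-carboxylate (trans) | COc1cc([C@@H]2Oc3cc(O[Si](C(C)C)(C(C)C)C(C)C)ccc3O[C@H]2C(=O)OC(C)(C)C)cc(OC)c1OCc1ccccc1
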